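Ring A, the 3,5-dihydroxyphenyl ring, has its two hydroxyl-bearing carbons separated by one CH, and the side chain carries oxygen at C2′, two atoms from ring carbon C1: the pattern of a folded tetraketide. The route therefore disconnects the ring bond between C1 and the neighbouring carbon, which in the precursor still bears a sacrificial carboxyl group. In one operation the key step joins C2 to C7 of an open-chain methyl (9R)-9-silyloxy-3,5,7-trioxoicosanoate, dehydrates and aromatizes, delivering the complete ring with both phenols and the side chain in place. The stereocentre is set earlier by asymmetric hydrogenation; decarboxylation and acetate adjustment finish the synthesis.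

Key step: step 5

Remark on numbering: unprimed C1–C20 refer to the icosanoate chain of the open-chain precursor, primed numbers to the tridecyl side chain, and ring A is the benzene ring.
Remark on the target: the stereocentre of the given SMILES is (R), and the CIP descriptor stays (R) in every intermediate because the priority order O > CH2–C(ring or carbonyl) > undecyl > H never changes.
Remark on design: the C9 oxygen is carried as a triisopropylsilyl ether, because it must outlast both cold and hot hydroxide. A free hydroxyl beside the ester or acid would lactonize to a 3,4-dihydroisocoumarin before CO2 is lost.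
Assumption: both starting materials are taken as purchasable.

Step 1
Reactants: 1 methyl 3-oxotetradecanoate
Product: 2 methyl (3R)-3-hydroxytetradecanoate
Conditions: RuCl2[(R)-BINAP] (0.1 mol %), H2 (50 bar), MeOH, 50 °C
Reagents that add atoms: none
Why: Noyori asymmetric hydrogenation of a β-keto ester, in which the ester carbonyl chelates ruthenium and the (R)-BINAP ligand directs hydride to the ketone face that gives the (3R)-alcohol of simple 3-oxoalkanoates.

Step 2
Reactants: 2 methyl (3R)-3-hydroxytetradecanoate
Product: 3 methyl (3R)-3-[(triisopropylsilyl)oxy]tetradecanoate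
Conditions: i-Pr3SiOTf, 2,6-lutidine, CH2Cl2, 0 °C to rt
Reagents that add atoms: triisopropylsilyl trifluoromethanesulfonate, CC(C)[Si](C(C)C)(C(C)C)OS(=O)(=O)C(F)(F)F
Why: O-silylation of a secondary alcohol with a silyl triflate and a hindered pyridine base, which touches no bond at the stereocentre.

Step 3
Reactants: 3 methyl (3R)-3-[(triisopropylsilyl)oxy]tetradecanoate
Product: 4 (3R)-N-methoxy-N-methyl-3-[(triisopropylsilyl)oxy]tetradecanamide
Conditions: MeNH(OMe)·HCl, i-PrMgCl, THF, −20 to 0 °C
Reagents that add atoms: N,O-dimethylhydroxylamine hydrochloride, CNOC.Cl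
Why: Weinreb amidation of an ester by the chloromagnesium amide made in the flask, a nucleophilic but weakly basic reagent that should leave the β-silyloxy group and the stereocentre untouched.

Step 4
Reactants: 4 (3R)-N-methoxy-N-methyl-3-[(triisopropylsilyl)oxy]tetradecanamide; 5 methyl 3,5-dioxohexanoate
Product: 8 methyl (9R)-3,5,7-trioxo-9-[(triisopropylsilyl)oxy]icosanoate, via trilithium trianion 6 (not isolated), via tetrahedral lithium adduct 7 (not isolated)
Conditions: 5 (2 equiv), LiN(i-Pr)2 (6.2 equiv), THF, −78 to 0 °C; then 4, −78 to −20 °C; AcOH, −78 °C; crude 8 used at once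
Reagents that add atoms: none
Why: C-acylation of a 1,3,5-tricarbonyl polyanion with a Weinreb amide, in which the last-formed terminal C6 carbanion is the most nucleophilic site and the N-methoxy chelate holds the tetrahedral adduct until the acidic quench, so a single acyl transfer should occur.

Step 5
Reactants: 8 methyl (9R)-3,5,7-trioxo-9-[(triisopropylsilyl)oxy]icosanoate
Product: 10 methyl 2,4-dihydroxy-6-[(2R)-2-[(triisopropylsilyl)oxy]tridecyl]benzoate, via cyclic aldol 9 (not isolated)
Conditions: 1 M aq KOH (5 equiv), THF, 0 °C to rt, N2; then 1 M HCl to pH 4, 0 °C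
Reagents that add atoms: none
Why: Hydroxide converts 8 into its polyenolate; the C2 carbanion, flanked by the ester and the C3 ketone, adds to the C7 carbonyl to give the cyclohexanedione aldol 9, which loses water by E1cB and tautomerizes to the phenol, the gain in aromaticity making the sequence irreversible. This is the established base-mediated aldol cyclization of 3,5,7-triketo esters to β-resorcylates, the laboratory model of polyketide folding. Ring A closes in a 6-(enolendo)-exo-trig mode, with the C2=C3 enolate double bond inside the new ring and the C7 carbonyl oxygen outside it. No stereocentre is created, since the ring carbons of 9 all become sp2, and C9, set in step 1, lies outside the reacting array and bears no acidic hydrogen. The step needs C2-to-C7 aldol closure and not C6-to-C1 Claisen closure, lactonization to a 4-hydroxy-2-pyranone, ester hydrolysis or loss of silanolate. A cold, aqueous, non-chelating hydroxide medium favours the aldol mode and keeps saponification slower than ring closure, and C8, the only carbon whose deprotonation could expel the C9 silyloxy group, is the least acidic methylene of an already anionic chain.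

Step 6
Reactants: 10 methyl 2,4-dihydroxy-6-[(2R)-2-[(triisopropylsilyl)oxy]tridecyl]benzoate
Product: 12 5-[(2R)-2-[(triisopropylsilyl)oxy]tridecyl]benzene-1,3-diol, via resorcylic acid 11 (not isolated)
Conditions: 4 M aq KOH, MeOH, reflux, N2; 1 M HCl to pH 3, 0 °C; toluene, 100 °C
Reagents that add atoms: none
Why: Saponification of the hindered ester under forcing alkali followed by protodecarboxylation (retro-Kolbe–Schmitt) of the 2,4-dihydroxybenzoic acid, made easy by ortho and para hydroxyls that stabilize ipso protonation, while the triisopropylsilyl ether should withstand the alkali and keep the C2′ oxygen from lactonizing onto the carboxyl group.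

Step 7
Reactants: 12 5-[(2R)-2-[(triisopropylsilyl)oxy]tridecyl]benzene-1,3-diol
Product: 14 5-[(2R)-2-(acetyloxy)tridecyl]-1,3-phenylene diacetate, via triol 13 (not isolated)
Conditions: Bu4NF (4 equiv), THF, rt to 40 °C; then Ac2O, pyridine, DMAP (cat.), rt
Reagents that add atoms: acetic anhydride, CC(=O)OC(C)=O
Why: Fluoride-induced Si–O cleavage followed in the same flask by DMAP-catalysed acetylation of all three hydroxyls, neither of which breaks the C–O bond at the stereocentre, so the configuration is retained and the polar triol need not be separated from ammonium salts.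

Step 8
Reactants: 14 5-[(2R)-2-(acetyloxy)tridecyl]-1,3-phenylene diacetate
Product: 15 (2R)-1-(3,5-dihydroxyphenyl)tridecan-2-yl acetate
Conditions: NH4OAc (8 equiv), MeOH/H2O (4:1), rt
Reagents that add atoms: none
Why: Chemoselective near-neutral methanolysis of aryl acetates, in which phenoxide is a far better leaving group than a secondary alkoxide, so the two phenyl esters should be cleaved while the hindered alkyl acetate stays and no acyl migration to the remote meta phenols is geometrically possible.

Compound list
1 | methyl 3-oxotetradecanoate | CCCCCCCCCCCC(=O)CC(=O)OC | starting material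
2 | methyl (3R)-3-hydroxytetradecanoate | CCCCCCCCCCC[C@H](CC(=O)OC)O | intermediate
3 | methyl (3R)-3-[(triisopropylsilyl)oxy]tetradecanoate | CCCCCCCCCCC[C@H](CC(=O)OC)O[Si](C(C)C)(C(C)C)C(C)C | intermediate
4 | (3R)-N-methoxy-N-methyl-3-[(triisopropylsilyl)oxy]tetradecanamide | CCCCCCCCCCC[C@H](CC(=O)N(C)OC)O[Si](C(C)C)(C(C)C)C(C)C | intermediate
5 | methyl 3,5-dioxohexanoate | COC(=O)CC(=O)CC(C)=O | starting material
6 | trilithium trianion of methyl 3,5-dioxohexanoate (C2, C4 and C6 deprotonated; not isolated) | [Li+].[Li+].[Li+].COC(=O)[CH-]C(=O)[CH-]C(=O)[CH2-] | intermediate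
7 | tetrahedral lithium adduct of 6 with 4 (trilithium salt, new carbinolamine carbon unassigned; not isolated) | [Li+].[Li+].[Li+].CCCCCCCCCCC[C@H](CC([O-])(CC(=O)[CH-]C(=O)[CH-]C(=O)OC)N(C)OC)O[Si](C(C)C)(C(C)C)C(C)C | intermediate
8 | methyl (9R)-3,5,7-trioxo-9-[(triisopropylsilyl)oxy]icosanoate (keto/enol tautomers) | CCCCCCCCCCC[C@H](CC(=O)CC(=O)CC(=O)CC(=O)OC)O[Si](C(C)C)(C(C)C)C(C)C | intermediate
9 | methyl 2-hydroxy-4,6-dioxo-2-[(2R)-2-[(triisopropylsilyl)oxy]tridecyl]cyclohexane-1-carboxylate (cyclic aldol, ring stereocentres transient; not isolated) | CCCCCCCCCCC[C@H](CC1(O)CC(=O)CC(=O)C1C(=O)OC)O[Si](C(C)C)(C(C)C)C(C)C | intermediate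
10 | methyl 2,4-dihydroxy-6-[(2R)-2-[(triisopropylsilyl)oxy]tridecyl]benzoate | CCCCCCCCCCC[C@H](Cc1cc(O)cc(O)c1C(=O)OC)O[Si](C(C)C)(C(C)C)C(C)C | intermediate
11 | 2,4-dihydroxy-6-[(2R)-2-[(triisopropylsilyl)oxy]tridecyl]benzoic acid (not isolated) | CCCCCCCCCCC[C@H](Cc1cc(O)cc(O)c1C(=O)O)O[Si](C(C)C)(C(C)C)C(C)C | intermediate
12 | 5-[(2R)-2-[(triisopropylsilyl)oxy]tridecyl]benzene-1,3-diol | CCCCCCCCCCC[C@H](Cc1cc(O)cc(O)c1)O[Si](C(C)C)(C(C)C)C(C)C | intermediate
13 | 5-[(2R)-2-hydroxytridecyl]benzene-1,3-diol (not isolated) | CCCCCCCCCCC[C@H](Cc1cc(O)cc(O)c1)O | intermediate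
14 | 5-[(2R)-2-(acetyloxy)tridecyl]-1,3-phenylene diacetate | CCCCCCCCCCC[C@H](Cc1cc(OC(C)=O)cc(OC(C)=O)c1)OC(C)=O | intermediate
15 | (2R)-1-(3,5-dihydroxyphenyl)tridecan-2-yl acetate | CCCCCCCCCCC[C@H](Cc1cc(O)cc(O)c1)OC(C)=O | target

Total step count: 8
Longest linear sequence: 8 steps (1 to 15); 5 enters at step 4 as purchased.

Steps most likely to fail

1. Step 5. The polyenolate may close in the wrong sense (C6 onto the ester carbonyl, or an enol oxygen onto the ester to give a pyranone), the ester may hydrolyse before ring closure, or base may expel the silyloxy group. The fallback sets out from 4 and builds the same ring from a dioxinone, in which the carboxyl carbon is locked in an acetonide so that Claisen closure, lactonization and saponification are impossible and only an amine base is needed. Commercial 2,2,6-trimethyl-4H-1,3-dioxin-4-one would be lithiated at the methyl group (LiN(SiMe3)2, THF, −78 °C) and acetylated with acetyl chloride to give 2,2-dimethyl-6-(2-oxopropyl)-4H-1,3-dioxin-4-one F1. Its dianion (LiN(i-Pr)2, 2.2 equiv, THF, −78 °C) would be C-acylated at the methyl terminus by 4 to give 2,2-dimethyl-6-[(6R)-2,4-dioxo-6-[(triisopropylsilyl)oxy]heptadecyl]-4H-1,3-dioxin-4-one F2. Et3N in CH2Cl2 at rt should then effect the aldol closure and dehydrative aromatization to 7-hydroxy-2,2-dimethyl-5-[(2R)-2-[(triisopropylsilyl)oxy]tridecyl]-4H-1,3-benzodioxin-4-one F3. Under the alkaline conditions of step 6, F3 opens with loss of acetone to the acid, so the fallback comes back to the route at 11.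

2. Step 4. The trianion may act as a base toward the α-CH2 of the Weinreb amide, returning starting amide or triggering β-elimination of silanolate, and the triketo ester may cyclize during work-up. The fallback sets out from 4 and replaces acyl transfer by an aldol addition followed by oxidation, since an aldehyde is captured far faster than it is enolized. Reduction of 4 with i-Bu2AlH (THF, −78 °C) should give (3R)-3-[(triisopropylsilyl)oxy]tetradecanal F4. Its addition to the trianion 6 at −78 °C should give methyl (9R)-7-hydroxy-3,5-dioxo-9-[(triisopropylsilyl)oxy]icosanoate F5 as a mixture of C7 epimers. Dess–Martin oxidation (CH2Cl2, NaHCO3, 0 °C) removes the C7 stereocentre, and the fallback comes back to the route at 8.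

3. Step 6. Acyl substitution may stall at the di-ortho-substituted, phenoxide-deactivated ester, and forcing it invites air oxidation of the resorcinol polyanion or slow loss of the silyl group followed by lactonization. The fallback sets out from 10 and cleaves the ester at its methyl carbon instead of its carbonyl carbon: LiI in pyridine at reflux under N2 (SN2 dealkylation by iodide) should give the lithium carboxylate without hydroxide or water. No compound outside the compound list arises (F0). Acidification gives the acid, so the fallback comes back to the route at 11, which is decarboxylated in toluene as in step 6.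

Further compounds
F1 | step 5 | 2,2-dimethyl-6-(2-oxopropyl)-4H-1,3-dioxin-4-one | CC(=O)CC1=CC(=O)OC(C)(C)O1
F2 | step 5 | 2,2-dimethyl-6-[(6R)-2,4-dioxo-6-[(triisopropylsilyl)oxy]heptadecyl]-4H-1,3-dioxin-4-one | CCCCCCCCCCC[C@H](CC(=O)CC(=O)CC1=CC(=O)OC(C)(C)O1)O[Si](C(C)C)(C(C)C)C(C)C
F3 | step 5 | 7-hydroxy-2,2-dimethyl-5-[(2R)-2-[(triisopropylsilyl)oxy]tridecyl]-4H-1,3-benzodioxin-4-one | CCCCCCCCCCC[C@H](Cc1cc(O)cc2OC(C)(C)OC(=O)c12)O[Si](C(C)C)(C(C)C)C(C)C
F4 | step 4 | (3R)-3-[(triisopropylsilyl)oxy]tetradecanal | CCCCCCCCCCC[C@H](CC=O)O[Si](C(C)C)(C(C)C)C(C)C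
F5 | step 4 | methyl (9R)-7-hydroxy-3,5-dioxo-9-[(triisopropylsilyl)oxy]icosanoate (C7 epimers) | CCCCCCCCCCC[C@H](CC(O)CC(=O)CC(=O)CC(=O)OC)O[Si](C(C)C)(C(C)C)C(C)C
F0 | step 6 | none | none
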